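**Retrosynthetic overview**
1. The last two operations only unmask oxygen. Bu4NF removes two silyl groups, and BBr3 cleaves ten methyl and two ethyl ethers of the finished hexacycle.
2. Feature used: in each terminal ring (A, F), C1 carries ring B (or D) and lies between C2–OH and C6–OH. Its partner, C3 of ring B (or D), lies between C2–O and C4–O. This tetra-ortho-oxygenated aryl–aryl bond can be carried beforehand as the unhindered aryl–C(sp) bond of an ynol silyl ether.
3. Key disconnection: C1–C2 and C5–C6 are cut in ring A and in ring F. This leads to a B–C(E)–D core bis(siloxyalkyne) and two molecules of 3-ethoxycyclobutenone (two-directional Danheiser benzannulation).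
4. Core: the siloxyalkynes come from two aryl bromides (Sonogashira, desilylation, acetylide oxygenation, O-silylation). The three C–O bonds at ring C come from a double SNAr ortho to a formyl group, Baeyer–Villiger exchange of CHO for OH, and metal-free O-arylation with an aryliodonium salt.
5. Ring order: B, C, D and E are bought as benzene rings and joined (B and D to C, then E). A and F are the only rings constructed, both in one flask.

Key step: step 10

Assumption: 3-ethoxycyclobut-2-en-1-one is taken as a catalogue compound, distilled before use; the target carries no axial descriptor and its rings A and F are locally symmetric, so no atropisomer control is planned.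

**Step 1**
Reactants: 1 2,4,6-trimethoxybenzaldehyde
Product: 2 3-bromo-2,4,6-trimethoxybenzaldehyde
Conditions: NBS (1.0 equiv), MeCN, 0 °C to rt
Reagents that add atoms: N-bromosuccinimide, O=C1CCC(=O)N1Br
Why: Electrophilic aromatic bromination; C3 is ortho to two methoxy groups and para to the third, so one equivalent of NBS should substitute there once, and the bromine then slows a second attack at C5.

**Step 2**
Reactants: 2 3-bromo-2,4,6-trimethoxybenzaldehyde
Product: 4 3-bromo-2,4,6-trimethoxyphenol, via aryl formate 3 (not isolated)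
Conditions: mCPBA (1.05 equiv), CH2Cl2, 0 °C to rt; reductive wash; then NaOH, MeOH–H2O, 0 °C, argon; acidify
Reagents that add atoms: 3-chloroperoxybenzoic acid (mCPBA), O=C(OO)c1cccc(Cl)c1
Why: Baeyer–Villiger (Dakin-type) oxidation; the electron-rich aryl group migrates in the Criegee adduct in preference to hydride, the formate is saponified without isolation, and C–Br and the methyl ethers are inert to both reagents.

**Step 3**
Reactants: 4 3-bromo-2,4,6-trimethoxyphenol (2 equiv); 5 2,6-difluoro-4-methoxybenzaldehyde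
Product: 6 2,6-bis(3-bromo-2,4,6-trimethoxyphenoxy)-4-methoxybenzaldehyde
Conditions: Cs2CO3 (2.5 equiv), DMF, 100 °C, argon
Reagents that add atoms: none
Why: Twofold nucleophilic aromatic substitution (SNAr); both fluorides sit ortho to the formyl group that stabilises the Meisenheimer adducts, the 4-methoxy group is meta to both reacting carbons and does not deactivate them, and the aryl bromides are untouched in the absence of a metal.

**Step 4**
Reactants: 6 2,6-bis(3-bromo-2,4,6-trimethoxyphenoxy)-4-methoxybenzaldehyde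
Product: 8 2,6-bis(3-bromo-2,4,6-trimethoxyphenoxy)-4-methoxyphenol, via core formate 7 (not isolated)
Conditions: mCPBA (1.1 equiv), CH2Cl2, 0 °C to rt; reductive wash; then NaOH, MeOH–THF–H2O, 0 °C, argon; acidify
Reagents that add atoms: 3-chloroperoxybenzoic acid (mCPBA), O=C(OO)c1cccc(Cl)c1
Why: Baeyer–Villiger (Dakin-type) oxidation; ring C bears oxygen at both ortho positions and at the para position, so aryl migration should be fast, and the spent activating group becomes the hydroxyl needed for the third ether bond.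

**Step 5**
Reactants: 9 5-iodo-1,2,3-trimethoxybenzene; 10 1,3,5-trimethoxybenzene
Product: 12 (3,4,5-trimethoxyphenyl)(2,4,6-trimethoxyphenyl)iodonium tosylate, via hydroxy(tosyloxy)iodoarene 11 (not isolated)
Conditions: mCPBA, TsOH·H2O, MeCN, 50 °C; then 10, 50 °C; trituration with Et2O
Reagents that add atoms: p-toluenesulfonic acid monohydrate, Cc1ccc(S(=O)(=O)O)cc1.O; 3-chloroperoxybenzoic acid, O=C(OO)c1cccc(Cl)c1 (its oxygen stays only in intermediate 11)
Why: One-pot oxidation of the aryl iodide to trivalent iodine followed by electrophilic aromatic substitution on the very nucleophilic 1,3,5-trimethoxybenzene, the general preparation of aryl(2,4,6-trimethoxyphenyl)iodonium tosylates.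

**Step 6**
Reactants: 8 2,6-bis(3-bromo-2,4,6-trimethoxyphenoxy)-4-methoxyphenol; 12 (3,4,5-trimethoxyphenyl)(2,4,6-trimethoxyphenyl)iodonium tosylate
Product: 14 1,3-bis(3-bromo-2,4,6-trimethoxyphenoxy)-5-methoxy-2-(3,4,5-trimethoxyphenoxy)benzene (dibromide core), via potassium phenoxide 13 (not isolated)
Conditions: KOt-Bu (1.05 equiv), THF, 0 °C; then 12, 50 °C, argon
Reagents that add atoms: potassium tert-butoxide, CC(C)(C)[O-].[K+] (potassium only in intermediate 13)
Why: Metal-free O-arylation of a phenoxide with a diaryliodonium salt (ligand exchange at trivalent iodine, then ligand coupling); the more electron-rich 2,4,6-trimethoxyphenyl group stays on iodine as the dummy ligand, the method tolerates 2,6-disubstituted phenols, and the lack of a transition metal preserves both C–Br bonds.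

**Step 7**
Reactants: 14 dibromide core
Product: 15 1,3-bis{2,4,6-trimethoxy-3-[(triisopropylsilyl)ethynyl]phenoxy}-5-methoxy-2-(3,4,5-trimethoxyphenoxy)benzene
Conditions: HC≡CSi(i-Pr)3 (3 equiv), PdCl2(MeCN)2 (cat.), XPhos (cat.), Cs2CO3, MeCN–dioxane, 85 °C
Reagents that add atoms: (triisopropylsilyl)acetylene, C#C[Si](C(C)C)(C(C)C)C(C)C
Why: Copper-free Sonogashira coupling; the bulky electron-rich biaryl phosphine lets zerovalent palladium insert into electron-rich, di-ortho-substituted aryl bromides, and the triisopropylsilyl cap withstands the carbonate base and prevents a second coupling at the alkyne.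

**Step 8**
Reactants: 15 bis(silylalkyne) core
Product: 16 1,3-bis(3-ethynyl-2,4,6-trimethoxyphenoxy)-5-methoxy-2-(3,4,5-trimethoxyphenoxy)benzene
Conditions: Bu4NF, wet THF, 0 °C to rt
Reagents that add atoms: none
Why: Fluoride-induced protodesilylation of an alkynylsilane; the strong Si–F bond drives release of the acetylide, water protonates it, and nothing else in the molecule responds to fluoride.

**Step 9**
Reactants: 16 bis(terminal alkyne) core
Product: 19 1,3-bis{2,4,6-trimethoxy-3-[(triisopropylsiloxy)ethynyl]phenoxy}-5-methoxy-2-(3,4,5-trimethoxyphenoxy)benzene (core bis(siloxyalkyne)), via dilithium diacetylide 17 (not isolated), via dilithium bis-ynolate 18 (not isolated)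
Conditions: n-BuLi (2.0 equiv), THF, −78 °C; transfer to LiOOt-Bu [anhydrous t-BuOOH + LiN(SiMe3)2, THF, −78 °C]; −78 to 0 °C; then i-Pr3SiOTf, −78 to 0 °C; aq. NaHCO3/pentane work-up, Et3N-deactivated silica
Reagents that add atoms: tert-butyl hydroperoxide, CC(C)(C)OO; triisopropylsilyl trifluoromethanesulfonate, CC(C)[Si](OS(=O)(=O)C(F)(F)F)(C(C)C)C(C)C; n-butyllithium, [Li]CCCC (lithium only in intermediates 17 and 18)
Why: Electrophilic oxygenation of a lithium acetylide by lithium tert-butyl peroxide gives the lithium ynolate, and the bulky silyl triflate traps it on oxygen rather than carbon; at −78 °C the alkyne C–H is removed far faster than any ring C–H lying between two methoxy groups.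

**Step 10**
Reactants: 19 core bis(siloxyalkyne); 20 3-ethoxycyclobut-2-en-1-one (two equivalents react, about four are charged)
Product: 25 hexacycle in which C3 of ring B and of ring D each carries a 4-ethoxy-2-hydroxy-6-(triisopropylsiloxy)phenyl ring, via vinylketene 21 (not isolated), via bis-vinylcyclobutenone 22 (not isolated), via bis-dienylketene 23 (not isolated), via bis-cyclohexadienone 24 (not isolated)
Conditions: 20 added in portions, toluene (about 0.5 M), 80 °C until the alkyne is consumed, then 110 °C, sealed tube, argon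
Reagents that add atoms: none
Why: Heat cleaves the C1–C4 bond of 20 in a four-electron electrocyclic opening to vinylketene 21, whose ketene C=C adds to each electron-rich triple bond of 19 in a [2+2] cycloaddition to give the 4-(1-ethoxyvinyl)cyclobutenone arms of 22. A second four-electron opening unrolls each arm to the dienylketene of 23, and a six-electron electrocyclization between the ketene carbon and the terminal CH2 carbon closes rings A and F as the cyclohexadienones of 24, which tautomerise to the phenols of 25; each six-membered ring is thus closed pericyclically after its two new skeletal bonds, C1–C2(OH) and C6(OSi)–C5H, have been made. This is the Danheiser benzannulation, and its closest known form is the pairing of cyclobutenones with trialkylsiloxyalkynes to give resorcinol monosilyl ethers. The selectivity required is the regiochemistry of the [2+2] step, and it is secured by donation from the ynol oxygen, which makes the aryl-bearing alkyne carbon the nucleophilic terminus that bonds to the ketene carbonyl carbon, so that ring B (or D) ends up between OH and OSi. The linear alkyne holds the two ortho-methoxy groups of ring B (or D) away from the reacting carbon, so the crowded axis is never formed by joining two hindered arene carbons. No stereocentre persists (the sp3 CH of 22 is lost on ring opening), and the two hindered axes of 25 are unsymmetrical only through OH versus OSi, an element removed in step 11.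

**Step 11**
Reactants: 25 bis(silyl ether) hexacycle
Product: 26 hexacycle in which C3 of ring B and of ring D each carries a 4-ethoxy-2,6-dihydroxyphenyl ring
Conditions: Bu4NF, AcOH, THF, 0 °C, argon
Reagents that add atoms: none
Why: Fluoride cleavage of aryl silyl ethers, buffered with acetic acid so that no electron-rich phenoxide lingers; rings A and F become locally symmetric, so any atropisomeric mixture of 25 should converge on one compound.

**Step 12**
Reactants: 26 tetraphenol hexacycle
Product: 27 target CNP0279880.0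
Conditions: BBr3 (large excess), CH2Cl2, −78 °C to rt, argon; H2O quench at 0 °C; Sephadex LH-20 with degassed solvents
Reagents that add atoms: none
Why: Lewis-acid cleavage of alkyl aryl ethers; BBr3 binds each ether oxygen and bromide removes the methyl or ethyl group by SN2, diaryl ether and biaryl bonds offer no sp3 carbon and stay intact, and hydrolysis of the aryl borates releases the sixteen hydroxyl groups.

**Compound list**
1 | 2,4,6-trimethoxybenzaldehyde | COc1cc(OC)c(C=O)c(OC)c1 | starting material
2 | 3-bromo-2,4,6-trimethoxybenzaldehyde | O=Cc1c(OC)c(Br)c(OC)cc1OC | intermediate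
3 | 3-bromo-2,4,6-trimethoxyphenyl formate | O=COc1c(OC)c(Br)c(OC)cc1OC | intermediate
4 | 3-bromo-2,4,6-trimethoxyphenol | Oc1c(OC)c(Br)c(OC)cc1OC | intermediate
5 | 2,6-difluoro-4-methoxybenzaldehyde | COc1cc(F)c(C=O)c(F)c1 | starting material
6 | 2,6-bis(3-bromo-2,4,6-trimethoxyphenoxy)-4-methoxybenzaldehyde | COc1cc(Oc2c(OC)cc(OC)c(Br)c2OC)c(C=O)c(Oc2c(OC)cc(OC)c(Br)c2OC)c1 | intermediate
7 | 2,6-bis(3-bromo-2,4,6-trimethoxyphenoxy)-4-methoxyphenyl formate | COc1cc(Oc2c(OC)cc(OC)c(Br)c2OC)c(OC=O)c(Oc2c(OC)cc(OC)c(Br)c2OC)c1 | intermediate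
8 | 2,6-bis(3-bromo-2,4,6-trimethoxyphenoxy)-4-methoxyphenol | COc1cc(Oc2c(OC)cc(OC)c(Br)c2OC)c(O)c(Oc2c(OC)cc(OC)c(Br)c2OC)c1 | intermediate
9 | 5-iodo-1,2,3-trimethoxybenzene | COc1cc(I)cc(OC)c1OC | starting material
10 | 1,3,5-trimethoxybenzene | COc1cc(OC)cc(OC)c1 | starting material
11 | 5-[hydroxy(tosyloxy)iodo]-1,2,3-trimethoxybenzene | COc1cc(I(O)OS(=O)(=O)c2ccc(C)cc2)cc(OC)c1OC | intermediate
12 | (3,4,5-trimethoxyphenyl)(2,4,6-trimethoxyphenyl)iodonium tosylate | COc1cc(OC)c([I+]c2cc(OC)c(OC)c(OC)c2)c(OC)c1.Cc1ccc(S(=O)(=O)[O-])cc1 | intermediate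
13 | potassium 2,6-bis(3-bromo-2,4,6-trimethoxyphenoxy)-4-methoxyphenoxide | COc1cc(Oc2c(OC)cc(OC)c(Br)c2OC)c([O-])c(Oc2c(OC)cc(OC)c(Br)c2OC)c1.[K+] | intermediate
14 | 1,3-bis(3-bromo-2,4,6-trimethoxyphenoxy)-5-methoxy-2-(3,4,5-trimethoxyphenoxy)benzene | COc1cc(Oc2c(OC)cc(OC)c(Br)c2OC)c(Oc2cc(OC)c(OC)c(OC)c2)c(Oc2c(OC)cc(OC)c(Br)c2OC)c1 | intermediate
15 | 1,3-bis{2,4,6-trimethoxy-3-[(triisopropylsilyl)ethynyl]phenoxy}-5-methoxy-2-(3,4,5-trimethoxyphenoxy)benzene | COc1cc(Oc2c(OC)cc(OC)c(C#C[Si](C(C)C)(C(C)C)C(C)C)c2OC)c(Oc2cc(OC)c(OC)c(OC)c2)c(Oc2c(OC)cc(OC)c(C#C[Si](C(C)C)(C(C)C)C(C)C)c2OC)c1 | intermediate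
16 | 1,3-bis(3-ethynyl-2,4,6-trimethoxyphenoxy)-5-methoxy-2-(3,4,5-trimethoxyphenoxy)benzene | COc1cc(Oc2c(OC)cc(OC)c(C#C)c2OC)c(Oc2cc(OC)c(OC)c(OC)c2)c(Oc2c(OC)cc(OC)c(C#C)c2OC)c1 | intermediate
17 | dilithium diacetylide of 16 | COc1cc(Oc2c(OC)cc(OC)c(C#C[Li])c2OC)c(Oc2cc(OC)c(OC)c(OC)c2)c(Oc2c(OC)cc(OC)c(C#C[Li])c2OC)c1 | intermediate
18 | dilithium bis(ynolate) of the core | COc1cc(Oc2c(OC)cc(OC)c(C#CO[Li])c2OC)c(Oc2cc(OC)c(OC)c(OC)c2)c(Oc2c(OC)cc(OC)c(C#CO[Li])c2OC)c1 | intermediate
19 | 1,3-bis{2,4,6-trimethoxy-3-[(triisopropylsiloxy)ethynyl]phenoxy}-5-methoxy-2-(3,4,5-trimethoxyphenoxy)benzene | COc1cc(Oc2c(OC)cc(OC)c(C#CO[Si](C(C)C)(C(C)C)C(C)C)c2OC)c(Oc2cc(OC)c(OC)c(OC)c2)c(Oc2c(OC)cc(OC)c(C#CO[Si](C(C)C)(C(C)C)C(C)C)c2OC)c1 | intermediate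
20 | 3-ethoxycyclobut-2-en-1-one | CCOC1=CC(=O)C1 | starting material
21 | 3-ethoxybuta-1,3-dien-1-one (vinylketene) | C=C(OCC)C=C=O | intermediate
22 | core with two 4-(1-ethoxyvinyl)-3-(triisopropylsiloxy)-cyclobut-2-en-1-on-2-yl arms (transient CH centres, unassigned) | COc1cc(Oc2c(OC)cc(OC)c(C3=C(O[Si](C(C)C)(C(C)C)C(C)C)C(C(=C)OCC)C3=O)c2OC)c(Oc2cc(OC)c(OC)c(OC)c2)c(Oc2c(OC)cc(OC)c(C3=C(O[Si](C(C)C)(C(C)C)C(C)C)C(C(=C)OCC)C3=O)c2OC)c1 | intermediate
23 | core with two dienylketene arms, ketene-bearing carbon and ethoxyvinyl group cis on the central C=C | COc1cc(Oc2c(OC)cc(OC)c(C(=C=O)/C(O[Si](C(C)C)(C(C)C)C(C)C)=C\C(=C)OCC)c2OC)c(Oc2cc(OC)c(OC)c(OC)c2)c(Oc2c(OC)cc(OC)c(C(=C=O)/C(O[Si](C(C)C)(C(C)C)C(C)C)=C\C(=C)OCC)c2OC)c1 | intermediate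
24 | core with two 5-ethoxy-3-(triisopropylsiloxy)cyclohexa-2,4-dien-1-on-2-yl arms | COc1cc(Oc2c(OC)cc(OC)c(C3=C(O[Si](C(C)C)(C(C)C)C(C)C)C=C(OCC)CC3=O)c2OC)c(Oc2cc(OC)c(OC)c(OC)c2)c(Oc2c(OC)cc(OC)c(C3=C(O[Si](C(C)C)(C(C)C)C(C)C)C=C(OCC)CC3=O)c2OC)c1 | intermediate
25 | hexacycle with rings A and F as 4-ethoxy-2-hydroxy-6-(triisopropylsiloxy)phenyl | COc1cc(Oc2c(OC)cc(OC)c(-c3c(O)cc(OCC)cc3O[Si](C(C)C)(C(C)C)C(C)C)c2OC)c(Oc2cc(OC)c(OC)c(OC)c2)c(Oc2c(OC)cc(OC)c(-c3c(O)cc(OCC)cc3O[Si](C(C)C)(C(C)C)C(C)C)c2OC)c1 | intermediate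
26 | hexacycle with rings A and F as 4-ethoxy-2,6-dihydroxyphenyl | COc1cc(Oc2c(OC)cc(OC)c(-c3c(O)cc(OCC)cc3O)c2OC)c(Oc2cc(OC)c(OC)c(OC)c2)c(Oc2c(OC)cc(OC)c(-c3c(O)cc(OCC)cc3O)c2OC)c1 | intermediate
27 | CNP0279880.0 | Oc1cc(O)c(-c2c(O)cc(O)c(Oc3cc(O)cc(Oc4c(O)cc(O)c(-c5c(O)cc(O)cc5O)c4O)c3Oc3cc(O)c(O)c(O)c3)c2O)c(O)c1 | target

**Totals**
Total step count: 12.
Longest linear sequence: 11 steps (steps 1–4 and 6–12). Step 5 is a one-step side branch.

**Steps most likely to fail**

Step 10. Several processes could undermine it.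
- Opening of the donor-stabilised cyclobutenone may be slower than thermal decay of the siloxyalkyne (silyl shift, or protonation by the phenol already formed).
- Surplus vinylketene may acylate the new phenols.
- The cascade may stop after one arm.

The fallback sets out from 14 and comes back at 27. It gives up ring construction in favour of cross-coupling. A twofold Suzuki–Miyaura coupling of 14 with 2,4,6-trimethoxyphenylboronic acid (used in excess to offset protodeboronation; Pd(OAc)2, SPhos, K3PO4, toluene–H2O, 100 °C) should give the hexadeca-O-methyl ether of the target F1. BBr3 (CH2Cl2, −78 °C to rt) then cleaves all sixteen methyl ethers to give 27.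

Step 9. The possible failures are these.
- Oxygen transfer may remain incomplete on one of the two acetylide arms.
- Ring lithiation between two methoxy groups may compete.
- Silylation may occur on carbon instead of oxygen.
- The very electron-rich ynol silyl ether may hydrolyse during isolation.

The fallback sets out from 14 and comes back at 27. It installs the ynol ether oxygen ready-made. Stille coupling of 14 with tributyl(ethoxyethynyl)stannane (Pd2(dba)3, P(t-Bu)3, CsF, dioxane, 80 °C) should give the core bis(ethoxyalkyne) F2. This compound takes the place of 19 in the same benzannulation with 20. The mixture is held in toluene at 80 °C until the alkyne is consumed, which stays below retro-ene loss of ethylene, and is then heated to 110 °C. The product should be the hexacycle with 2,4-diethoxy-6-hydroxyphenyl terminal rings F3. BBr3 then cleaves ten methyl and four ethyl ethers to give 27, and no desilylation step is needed.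

Step 6. Ligand coupling at the doubly flanked phenoxide may be sluggish. The wrong aryl group may be transferred from iodine, or the iodonium salt may decompose under base. The fallback sets out from 8 and 9 and comes back at 14. It uses copper-catalysed Ullmann-type ether synthesis: CuI, picolinic acid, K3PO4, DMSO, 80 °C. The unhindered aryl iodide 9 should react well ahead of the electron-rich, di-ortho-substituted aryl bromides of 8, and step 5 is no longer needed. No compound outside the list is made (none F0).

**Further compounds**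
F1 | step 10 | hexadeca-O-methyl ether of the target | COc1cc(Oc2c(OC)cc(OC)c(-c3c(OC)cc(OC)cc3OC)c2OC)c(Oc2cc(OC)c(OC)c(OC)c2)c(Oc2c(OC)cc(OC)c(-c3c(OC)cc(OC)cc3OC)c2OC)c1
F2 | step 9 | 1,3-bis[3-(ethoxyethynyl)-2,4,6-trimethoxyphenoxy]-5-methoxy-2-(3,4,5-trimethoxyphenoxy)benzene | COc1cc(Oc2c(OC)cc(OC)c(C#COCC)c2OC)c(Oc2cc(OC)c(OC)c(OC)c2)c(Oc2c(OC)cc(OC)c(C#COCC)c2OC)c1
F3 | step 9 | hexacycle with rings A and F as 2,4-diethoxy-6-hydroxyphenyl | COc1cc(Oc2c(OC)cc(OC)c(-c3c(O)cc(OCC)cc3OCC)c2OC)c(Oc2cc(OC)c(OC)c(OC)c2)c(Oc2c(OC)cc(OC)c(-c3c(O)cc(OCC)cc3OCC)c2OC)c1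
F0 | step 6 | none | none
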